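**Retrosynthetic overview**

1. Numbering: ring C1(=O)–C2=C3–C4(OMe)–C5H2–C6 (quaternary), side chain C8(H)Me–C7(H)OH–Ar. The γ-hydroxy enone (O7, C1=O, C2=C3) is read as an opened, carbonyl-transposed vinylogous ester. Closing O7 onto C1 and moving the carbonyl to C3 gives a tetrahydrobenzofuran-6-one; step 8 reverses this.
2. With oxygen on C1, C3 and C4, the ring C1–C6 is a dearomatised 4-methoxyresorcinol, and the quaternary C6 lies para to O3. The key cut is C6–allyl, made by oxidative dearomative para-allylation of a flat phenol (step 6). C4=C5 is then saturated by conjugate reduction, with C4 set under equilibrium control (step 7).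
3. The syn C7/C8 pair is a cis-2-aryl-3-methyl pair on the dihydrofuran ring. Both groups shield one face, so C6 is relayed from them. They are set together by one enantioselective syn hydrogenation of an achiral 2-aryl-3-methylbenzofuran (step 4).
4. The benzofuran comes from 3,4,5-trimethoxypropiophenone and a bromophenol (from O-benzylisovanillin) by enolate arylation and cyclodehydration (steps 1–3).
5. Ring order: the furan ring is closed first (step 3) and reduced (step 4). The carbocycle is carried as an arene and dearomatised (step 6). The furan ring is opened last (step 8).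

Key step: step 6

Locants: bicyclic compounds use benzofuran numbering. O1 = O7, C2 = C7, C3 = C8, C3a = C6, C4 = C5, C5 = C4, C6 = C3, C7 = C2, C7a = C1 of megaphone.

Assumption: the sense of induction of the Ru–NHC catalyst on 7 is not known in advance; the ligand antipode that delivers the (2R,3S) product is the one used.

**Step 1**
Reactants: 1 3-(benzyloxy)-4-methoxybenzaldehyde
Product: 3 3-(benzyloxy)-4-methoxyphenol, via aryl formate 2 (not isolated)
Conditions: mCPBA, CH2Cl2, 0 °C to rt; aq NaHCO3 wash; then K2CO3 (cat.), MeOH, rt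
Reagents that add atoms: mCPBA (3-chloroperoxybenzoic acid), O=C(OO)c1cccc(Cl)c1
Why: Baeyer–Villiger oxidation of an electron-rich benzaldehyde proceeds with aryl migration to formate 2, which catalytic base in methanol transesterifies to the phenol; no stereocentre is formed.

**Step 2**
Reactants: 3 3-(benzyloxy)-4-methoxyphenol
Product: 4 5-(benzyloxy)-2-bromo-4-methoxyphenol
Conditions: NBS (1.0 equiv), CH2Cl2, −20 to 0 °C
Reagents that add atoms: N-bromosuccinimide, O=C1CCC(=O)N1Br
Why: Electrophilic aromatic bromination should go to the carbon ortho to the free hydroxyl and para to the benzyloxy group, the most activated and least hindered site of a 3,4-dialkoxyphenol.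

**Step 3**
Reactants: 4 5-(benzyloxy)-2-bromo-4-methoxyphenol; 5 1-(3,4,5-trimethoxyphenyl)propan-1-one
Product: 7 6-(benzyloxy)-5-methoxy-3-methyl-2-(3,4,5-trimethoxyphenyl)-1-benzofuran, via hydroxyaryl ketone 6 (not isolated)
Conditions: Pd2(dba)3 (2.5 mol %), 2-(di-tert-butylphosphino)-1,1'-binaphthyl (6 mol %), NaOt-Bu (2.5 equiv), toluene, 80 °C; then CF3CO2H, CH2Cl2, rt
Reagents that add atoms: none
Why: Palladium-catalysed α-arylation of the ketone enolate with the o-bromophenoxide gives hydroxyaryl ketone 6, whose phenol adds to the ketone under acid and loses water to form the aromatic furan ring (cyclodehydration), which erases the stereocentre of 6.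

**Step 4**
Reactants: 7 6-(benzyloxy)-5-methoxy-3-methyl-2-(3,4,5-trimethoxyphenyl)-1-benzofuran
Product: 8 (2R,3S)-6-(benzyloxy)-5-methoxy-3-methyl-2-(3,4,5-trimethoxyphenyl)-2,3-dihydro-1-benzofuran (cis)
Conditions: [Ru(cod)(2-methylallyl)2] (5 mol %), SINpEt·HBF4 (10 mol %, whichever enantiomer leads to 8), KOt-Bu (15 mol %), hexane/toluene, H2 (80 bar), 40 °C
Reagents that add atoms: none
Why: Homogeneous asymmetric hydrogenation of the furan ring of benzofurans with chiral ruthenium bis(NHC) catalysts is a known reaction type in which syn delivery of H2 to one face of C2=C3 sets C2 and C3 together as the cis pair, the catalyst chooses the face, and the carbocyclic rings and the benzyl ether should stay untouched.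

**Step 5**
Reactants: 8 (2R,3S)-6-(benzyloxy)-5-methoxy-3-methyl-2-(3,4,5-trimethoxyphenyl)-2,3-dihydro-1-benzofuran
Product: 9 (2R,3S)-5-methoxy-3-methyl-2-(3,4,5-trimethoxyphenyl)-2,3-dihydro-1-benzofuran-6-ol (cis)
Conditions: H2 (1 atm), 10% Pd/C, EtOAc, rt
Reagents that add atoms: none
Why: Hydrogenolysis of the primary benzyl aryl ether on palladium is faster than cleavage of the secondary, ring-bound C2–O bond, so the phenol should be set free without change at C2 and C3.

**Step 6**
Reactants: 9 (2R,3S)-5-methoxy-3-methyl-2-(3,4,5-trimethoxyphenyl)-2,3-dihydro-1-benzofuran-6-ol; 10 allyltrimethylsilane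
Product: 11 (2R,3S,3aS)-5-methoxy-3-methyl-3a-(prop-2-en-1-yl)-2-(3,4,5-trimethoxyphenyl)-3,3a-dihydro-1-benzofuran-6(2H)-one
Conditions: PhI(OAc)2 (1.1 equiv), 10 (5 equiv), (CF3)2CHOH/CH2Cl2, −20 to 0 °C
Reagents that add atoms: none
Why: Ligand exchange of phenol 9 on iodine(III) and loss of iodobenzene in the ionising, weakly nucleophilic solvent gives a phenoxenium ion whose charge is shared by C5 (methoxy-oxocarbenium form), C7 and C3a; the soft π-nucleophile 10 adds in the vinylogous SN2'-like sense at C3a, and loss of the silyl group to acetate releases the allyl group and the cross-conjugated dienone 11. The closest known reaction type is the iodine(III)-mediated oxidative Hosomi–Sakurai para-allylation of 4-alkylphenols, which forms allyl-bearing quaternary carbons, supported by the acid-promoted substitution of quinone monoketals by π-nucleophiles at a ring carbon remote from the ketal carbon. No ring is closed; the step forms the C3a–allyl bond (C6–allyl of megaphone) and turns the flat arene into the carbocycle of the target. The only new stereocentre, C3a, is controlled by the adjacent C3 methyl group and the C2 aryl group, which lie on the same face of the planar cation, so 10 should approach from the opposite face and place allyl trans to methyl (3aS). The step needs para over ortho attack: C5 carries the methoxy group and attack there would give the less stable linear dienone, C7 is flanked by two oxygen-bearing carbons, and para attack uses the alkyl-stabilised cation terminus and keeps both the enol ether and the vinylogous ester conjugation. Low temperature and an excess of 10 should outrun loss of H-3, which would lead back to a benzofuran.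

**Step 7**
Reactants: 11 (2R,3S,3aS)-5-methoxy-3-methyl-3a-(prop-2-en-1-yl)-2-(3,4,5-trimethoxyphenyl)-3,3a-dihydro-1-benzofuran-6(2H)-one
Product: 13 (2R,3S,3aR,5R)-5-methoxy-3-methyl-3a-(prop-2-en-1-yl)-2-(3,4,5-trimethoxyphenyl)-3,3a,4,5-tetrahydro-1-benzofuran-6(2H)-one, via 5S epimer 12 (not isolated)
Conditions: Cu(OAc)2·H2O (5 mol %), 1,2-bis(diphenylphosphino)benzene (5 mol %), (MeO)2MeSiH, t-BuOH, toluene, 0 °C to rt; then NaOMe (cat.), MeOH, rt
Reagents that add atoms: none
Why: Ligated copper hydride conjugate reduction should pick the α-methoxy enone C4=C5, because C7=C7a is deactivated as a vinylogous ester and the isolated allyl group is inert to CuH, and C5, first set by protonation, is then equilibrated by methoxide through the enolate to the equatorial methoxy epimer trans to the pseudo-axial allyl group (5R), which avoids the 1,3-diaxial contact.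

**Step 8**
Reactants: 13 (2R,3S,3aR,5R)-5-methoxy-3-methyl-3a-(prop-2-en-1-yl)-2-(3,4,5-trimethoxyphenyl)-3,3a,4,5-tetrahydro-1-benzofuran-6(2H)-one
Product: 15 megaphone (4R,6R)-6-[(1R,2S)-1-hydroxy-1-(3,4,5-trimethoxyphenyl)propan-2-yl]-4-methoxy-6-(prop-2-en-1-yl)cyclohex-2-en-1-one, via allylic alcohol 14 (not isolated)
Conditions: i-Bu2AlH, CH2Cl2, −78 °C; then 1 M HCl, THF, 0 °C
Reagents that add atoms: water, O
Why: In this Stork–Danheiser-type transposition, 1,2-reduction of the vinylogous ester carbonyl gives allylic alcohol 14, which in dilute acid ionises to the oxygen-stabilised allyl cation, takes up water at C7a and collapses through the hemiketal to the enone, so the furan ring opens with the C2–O bond intact and C7, C8, C6 and C4 of megaphone unchanged.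

**Compound list**

1 | 3-(benzyloxy)-4-methoxybenzaldehyde | O=Cc1ccc(OC)c(OCc2ccccc2)c1 | starting material
2 | 3-(benzyloxy)-4-methoxyphenyl formate | O=COc1ccc(OC)c(OCc2ccccc2)c1 | intermediate
3 | 3-(benzyloxy)-4-methoxyphenol | Oc1ccc(OC)c(OCc2ccccc2)c1 | intermediate
4 | 5-(benzyloxy)-2-bromo-4-methoxyphenol | Oc1cc(OCc2ccccc2)c(OC)cc1Br | intermediate
5 | 1-(3,4,5-trimethoxyphenyl)propan-1-one | CCC(=O)c1cc(OC)c(OC)c(OC)c1 | starting material
6 | 2-[4-(benzyloxy)-2-hydroxy-5-methoxyphenyl]-1-(3,4,5-trimethoxyphenyl)propan-1-one (racemic) | CC(C(=O)c1cc(OC)c(OC)c(OC)c1)c1cc(OC)c(OCc2ccccc2)cc1O | intermediate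
7 | 6-(benzyloxy)-5-methoxy-3-methyl-2-(3,4,5-trimethoxyphenyl)-1-benzofuran | Cc1c(-c2cc(OC)c(OC)c(OC)c2)oc2cc(OCc3ccccc3)c(OC)cc12 | intermediate
8 | (2R,3S)-6-(benzyloxy)-5-methoxy-3-methyl-2-(3,4,5-trimethoxyphenyl)-2,3-dihydro-1-benzofuran | C[C@@H]1[C@H](c2cc(OC)c(OC)c(OC)c2)Oc2cc(OCc3ccccc3)c(OC)cc21 | intermediate
9 | (2R,3S)-5-methoxy-3-methyl-2-(3,4,5-trimethoxyphenyl)-2,3-dihydro-1-benzofuran-6-ol | C[C@@H]1[C@H](c2cc(OC)c(OC)c(OC)c2)Oc2cc(O)c(OC)cc21 | intermediate
10 | allyltrimethylsilane | C=CC[Si](C)(C)C | starting material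
11 | (2R,3S,3aS)-5-methoxy-3-methyl-3a-(prop-2-en-1-yl)-2-(3,4,5-trimethoxyphenyl)-3,3a-dihydro-1-benzofuran-6(2H)-one | C=CC[C@]12C=C(OC)C(=O)C=C1O[C@@H](c1cc(OC)c(OC)c(OC)c1)[C@H]2C | intermediate
12 | (2R,3S,3aR,5S)-5-methoxy-3-methyl-3a-(prop-2-en-1-yl)-2-(3,4,5-trimethoxyphenyl)-3,3a,4,5-tetrahydro-1-benzofuran-6(2H)-one | C=CC[C@]12C[C@H](OC)C(=O)C=C1O[C@@H](c1cc(OC)c(OC)c(OC)c1)[C@H]2C | intermediate
13 | (2R,3S,3aR,5R)-5-methoxy-3-methyl-3a-(prop-2-en-1-yl)-2-(3,4,5-trimethoxyphenyl)-3,3a,4,5-tetrahydro-1-benzofuran-6(2H)-one | C=CC[C@]12C[C@@H](OC)C(=O)C=C1O[C@@H](c1cc(OC)c(OC)c(OC)c1)[C@H]2C | intermediate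
14 | (2R,3S,3aR,5R)-5-methoxy-3-methyl-3a-(prop-2-en-1-yl)-2-(3,4,5-trimethoxyphenyl)-2,3,3a,4,5,6-hexahydro-1-benzofuran-6-ol (either C6 epimer, centre lost in the same step) | C=CC[C@]12C[C@@H](OC)C(O)C=C1O[C@@H](c1cc(OC)c(OC)c(OC)c1)[C@H]2C | intermediate
15 | megaphone, (4R,6R)-6-[(1R,2S)-1-hydroxy-1-(3,4,5-trimethoxyphenyl)propan-2-yl]-4-methoxy-6-(prop-2-en-1-yl)cyclohex-2-en-1-one | C=CC[C@]1([C@H](C)[C@@H](O)c2cc(OC)c(OC)c(OC)c2)C[C@@H](OC)C=CC1=O | target

**Step count**

Total step count: 8. Longest linear sequence: 8 (1 to 15); 5 and 10 are bought.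

**Steps most likely to fail**

First, step 6 (key step).
- What may go wrong: attack of the allylsilane at an ortho carbon instead of the hindered para carbon; loss of H-3 from the cation with re-aromatisation; or further oxidation while oxidant and nucleophile share one flask.
- Fallback: it sets out from 9 and comes back at 11, and it separates the oxidation from the C–C bond formation.
- 9 is oxidised with PhI(OAc)2 in methanol to the o-quinone monoketal (2R,3S)-5,5-dimethoxy-3-methyl-2-(3,4,5-trimethoxyphenyl)-2,3-dihydro-1-benzofuran-6(5H)-one F1, which is isolated.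
- F1 is then ionised with catalytic TMSOTf in CH2Cl2 at −78 °C in the presence of 10. The closed-shell ketal-derived oxocarbenium ion is substituted in the SN2' sense at C3a, under the same facial control by the C3 methyl and C2 aryl groups.

Second, step 4.
- What may go wrong: slow turnover or poor facial selectivity at the tetrasubstituted C2=C3 bond.
- Fallback: it sets out from 6 (isolated by leaving out the acid treatment of step 3) and comes back at 8. It sets the two centres by a stereoconvergent reduction instead of arene hydrogenation.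
- Ru(II)-TsDPEN transfer hydrogenation in HCO2H/Et3N under dynamic kinetic resolution racemises the labile α-aryl centre. It should give the Felkin–Anh anti alcohol (1S,2S)-2-[4-(benzyloxy)-2-hydroxy-5-methoxyphenyl]-1-(3,4,5-trimethoxyphenyl)propan-1-ol F2, with the catalyst antipode chosen for the (1S) carbinol.
- A Mitsunobu cycloetherification (PPh3, DIAD, THF, 0 °C), with the phenol as nucleophile, then closes the ring with inversion at the benzylic carbon to the cis compound 8.

Third, step 3.
- What may go wrong: sluggish oxidative addition of the very electron-rich bromophenoxide, with competing protodebromination or self-condensation of the ketone.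
- Fallback: it sets out from 3 and 5, comes back at 7, makes step 2 unnecessary, and reverses the polarity at C8.
- 5 is brominated with CuBr2 (EtOAc/CHCl3, reflux) to 2-bromo-1-(3,4,5-trimethoxyphenyl)propan-1-one F3.
- F3 is condensed with phenol 3 under TiCl4. Friedel–Crafts-type alkylation at the carbon ortho to OH and para to OBn is followed by cyclodehydration to the benzofuran.

**Further compounds**

F1 | step 6 | (2R,3S)-5,5-dimethoxy-3-methyl-2-(3,4,5-trimethoxyphenyl)-2,3-dihydro-1-benzofuran-6(5H)-one | C[C@@H]1[C@H](c2cc(OC)c(OC)c(OC)c2)OC2=CC(=O)C(OC)(OC)C=C21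
F2 | step 4 | (1S,2S)-2-[4-(benzyloxy)-2-hydroxy-5-methoxyphenyl]-1-(3,4,5-trimethoxyphenyl)propan-1-ol | C[C@@H](c1cc(OC)c(OCc2ccccc2)cc1O)[C@H](O)c1cc(OC)c(OC)c(OC)c1
F3 | step 3 | 2-bromo-1-(3,4,5-trimethoxyphenyl)propan-1-one | CC(Br)C(=O)c1cc(OC)c(OC)c(OC)c1
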